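A direct plan would keep a purchased pyrrole intact: linolenylmagnesium bromide A1 would be added to 1H-pyrrole-2-carbaldehyde A2 to give the pyrrolyl carbinol A3, hydride deoxygenation would then give the 2-alkylpyrrole A4, and a Vilsmeier–Haack formylation would finish. Its weakest steps would be:
- the Grignard addition, because the N–H (or N-metalated) formylpyrrole is a deactivated, vinylogous-amide carbonyl that would consume an excess of the precious polyene reagent;
- the hydride deoxygenation, because the acid-labile carbinol would have to pass through an azafulvene in refluxing LiAlH4;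
- the late formylation, which would add a single carbon to an air- and acid-sensitive alkylpyrrole at the very end.

The route exploits the fact that pyrrole carbons C2 and C5, both bonded to N1, stand in a 1,4-relationship: the ring is a 1,4-diketone plus ammonia in disguise. It is therefore not bought but assembled last, by disconnecting N1–C2, N1–C5 and C4–C5. A thiazolium-catalysed Stetter addition joins the C20 trienal 6 (C5 with the whole C19 chain) to the vinyl ketoacetal 11 (C2, C3, C4 and the masked formyl carbon); ammonia then closes the ring in the same flask and mild acid unmasks the aldehyde. One operation thus replaces organometallic addition to a pyrrole, carbinol deoxygenation and electrophilic formylation, and the Z,Z,Z-triene sees only weak base and weak acid.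

Key step: step 5

Assumption: the target has no stereocentre, so "single enantiomer" is read as the single (10Z,13Z,16Z) geometric isomer; all three Z-alkenes are carried in unchanged from linolenyl alcohol.

Step 1
Reactants: 1 linolenyl alcohol [(9Z,12Z,15Z)-octadeca-9,12,15-trien-1-ol]
Product: 2 linolenyl bromide [(3Z,6Z,9Z)-18-bromooctadeca-3,6,9-triene]
Conditions: CBr4 (1.3 eq), PPh3 (1.4 eq), CH2Cl2, 0 °C → rt, Ar
Reagents that add atoms: carbon tetrabromide, BrC(Br)(Br)Br
Why: Appel reaction, in which bromide displaces the alkoxyphosphonium group of the primary alcohol by SN2 under neutral conditions that should leave the skipped Z,Z,Z-triene untouched.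

Step 2
Reactants: 2 linolenyl bromide; 3 acetaldehyde N-tert-butylimine
Product: 6 (11Z,14Z,17Z)-icosa-11,14,17-trienal, via lithio azaenolate 4 (not isolated), via N-tert-butyl aldimine 5 (not isolated)
Conditions: 3 (1.5 eq), LDA (1.5 eq), THF, −78 → 0 °C; then 2, −78 °C → rt; then aq. oxalic acid, pentane, rt
Reagents that add atoms: water, O
Why: Metalloenamine (Stork–Wittig azaenolate) alkylation, in which the 1-azaallyllithium should be C-alkylated by the primary bromide (the tert-butyl group blocking N-alkylation) and the aldimine should be hydrolysed at pH about 4, a two-carbon homologation that never exposes the bis-allylic positions to free strong base.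

Step 3
Reactants: 7 ethyl diethoxyacetate
Product: 8 2,2-diethoxy-N-methoxy-N-methylacetamide
Conditions: MeNH(OMe)·HCl (1.5 eq), i-PrMgCl (3.0 eq), THF, −20 → 0 °C
Reagents that add atoms: N,O-dimethylhydroxylamine hydrochloride, CNOC.Cl
Why: Weinreb amide formation by aminolysis of the ester with the chloromagnesium amide made in the flask, which should outpace Grignard addition and leave the base-stable acetal intact.

Step 4
Reactants: 8 2,2-diethoxy-N-methoxy-N-methylacetamide; 9 vinylmagnesium bromide
Product: 11 1,1-diethoxybut-3-en-2-one, via magnesium chelate 10 (not isolated)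
Conditions: 9 (1.2 eq), THF, −78 → 0 °C; inverse quench into cold 1 M HCl/Et2O; distil with BHT, store at −20 °C
Reagents that add atoms: none
Why: Weinreb ketone synthesis, in which the five-membered magnesium chelate should prevent over-addition and the acidic inverse quench should protonate the released N,O-dimethylhydroxylamine before it can add to the new enone.

Step 5
Reactants: 6 (11Z,14Z,17Z)-icosa-11,14,17-trienal; 11 1,1-diethoxybut-3-en-2-one
Product: 14 Mycalazal 20 [5-[(10Z,13Z,16Z)-nonadeca-10,13,16-trien-1-yl]-1H-pyrrole-2-carbaldehyde], via 1,4-diketone 12 (not isolated), via pyrrolyl diethyl acetal 13 (not isolated)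
Conditions: 3-benzyl-5-(2-hydroxyethyl)-4-methylthiazolium chloride (0.2 eq), Et3N (0.5 eq), 11 (1.3 eq, slow addition), EtOH, 70 °C, Ar; then NH4OAc (10 eq), AcOH, 70 °C; then 1 M HCl, THF, rt
Reagents that add atoms: ammonium acetate, CC(=O)[O-].[NH4+]; water, O
Why: The thiazol-2-ylidene released by Et3N should add to aldehyde 6 to give the Breslow intermediate, an acyl anion equivalent that adds in conjugate fashion to the terminal CH2 of enone 11 (Stetter reaction) and so forms the C4–C5 bond of 1,4-diketone 12. Ammonia from NH4OAc should then condense with both carbonyl groups (Paal–Knorr): the hemiaminal nitrogen formed at one carbonyl attacks the other in a 5-exo-trig closure, so that N1–C2 and N1–C5 are formed and double dehydration aromatises the ring to 13. The closest known reaction type is the one-pot Stetter/Paal–Knorr pyrrole synthesis from aliphatic aldehydes, vinyl ketones and an amine source. No stereocentre is formed, and the substitution pattern is fixed by the components, because the chain can enter only with the aldehyde carbon (C5) and the acetal only with the enone carbonyl (C2). The step needs 1,4- rather than 1,2-addition of the Breslow intermediate, which the unhindered vinyl terminus activated by the α-ketoacetal should secure while acyloin formation stays reversible, and the Z-alkenes meet no strong base, hydride, metal or radical. Dilute acid should finally ionise the pyrrolylic acetal through a stabilised azafulvenium ion, and water delivers aldehyde 14.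

Compound list
1 | linolenyl alcohol, (9Z,12Z,15Z)-octadeca-9,12,15-trien-1-ol | CC/C=C\C/C=C\C/C=C\CCCCCCCCO | starting material
2 | linolenyl bromide, (3Z,6Z,9Z)-18-bromooctadeca-3,6,9-triene | CC/C=C\C/C=C\C/C=C\CCCCCCCCBr | intermediate
3 | acetaldehyde N-tert-butylimine, (E)-N-tert-butylethanimine | C/C=N/C(C)(C)C | starting material
4 | lithio azaenolate, lithium N-tert-butyl-N-ethenylamide | [Li]N(C=C)C(C)(C)C | intermediate
5 | (1E,11Z,14Z,17Z)-N-tert-butylicosa-11,14,17-trien-1-imine | CC/C=C\C/C=C\C/C=C\CCCCCCCCC/C=N/C(C)(C)C | intermediate
6 | (11Z,14Z,17Z)-icosa-11,14,17-trienal | CC/C=C\C/C=C\C/C=C\CCCCCCCCCC=O | intermediate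
7 | ethyl diethoxyacetate | CCOC(=O)C(OCC)OCC | starting material
8 | 2,2-diethoxy-N-methoxy-N-methylacetamide | CCOC(OCC)C(=O)N(C)OC | intermediate
9 | vinylmagnesium bromide | C=C[Mg]Br | starting material
10 | magnesium chelate, bromomagnesium 1,1-diethoxy-2-[methoxy(methyl)amino]but-3-en-2-olate | CCOC(OCC)C(C=C)(O[Mg]Br)N(C)OC | intermediate
11 | 1,1-diethoxybut-3-en-2-one | C=CC(=O)C(OCC)OCC | intermediate
12 | (15Z,18Z,21Z)-1,1-diethoxytetracosa-15,18,21-triene-2,5-dione | CC/C=C\C/C=C\C/C=C\CCCCCCCCCC(=O)CCC(=O)C(OCC)OCC | intermediate
13 | 2-(diethoxymethyl)-5-[(10Z,13Z,16Z)-nonadeca-10,13,16-trien-1-yl]-1H-pyrrole | CC/C=C\C/C=C\C/C=C\CCCCCCCCCc1ccc(C(OCC)OCC)[nH]1 | intermediate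
14 | Mycalazal 20, 5-[(10Z,13Z,16Z)-nonadeca-10,13,16-trien-1-yl]-1H-pyrrole-2-carbaldehyde | CC/C=C\C/C=C\C/C=C\CCCCCCCCCc1ccc(C=O)[nH]1 | target

Total step count: 5
Longest linear sequence: 3 steps (steps 1, 2 and 5); the enone branch (steps 3 and 4) is 2 steps.

Steps most likely to fail

1. Step 5. The Breslow intermediate may be diverted into acyloin self-condensation, or the activated enone may oligomerise under carbene and amine, so that little 1,4-diketone reaches the ammonia stage. The fallback would make the C4–C5 bond from an acetylide and close the ring by hydroamination, setting out from 2 and 11. Bromide 2 with lithium acetylide–ethylenediamine complex in DMSO should give (11Z,14Z,17Z)-icosa-11,14,17-trien-1-yne F1 by SN2 displacement. Pd(OAc)2/PMe3-catalysed conjugate addition of this terminal alkyne to 11 should then give (15Z,18Z,21Z)-1,1-diethoxytetracosa-15,18,21-trien-5-yn-2-one F2 without touching the alkenes. With ammonia in methanol and a catalytic gold(III) salt, the ketimine nitrogen should attack the alkyne 5-exo-dig and the exocyclic alkene should tautomerise into the ring. The route is rejoined at 13, which is hydrolysed to 14 as in step 5.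

2. Step 4. The free vinyl ketone may be lost to polymerisation on distillation or to aza-Michael addition of the released hydroxylamine during work-up. The fallback would carry the enone as a storable Mannich base, setting out from 8. Methylmagnesium bromide should give 1,1-diethoxypropan-2-one F3 from the Weinreb amide. A Mannich reaction at its methyl group with dimethylmethyleneiminium iodide in MeCN should give 4-(dimethylamino)-1,1-diethoxybutan-2-one F4 after basic work-up. Charged into step 5 in place of 11, it should release 11 in the flask by β-elimination under Et3N at 70 °C, so that the route is rejoined at 11 and continues to 12.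

3. Step 2. Alkylation of the azaenolate may suffer from E2 elimination of the bromide or from dialkylation, and the unbranched aldehyde may undergo aldol self-condensation during imine hydrolysis. The fallback would introduce the two carbons at the nitrile oxidation level, setting out from 2. Lithioacetonitrile (MeCN, n-BuLi, THF, −78 °C) should give (11Z,14Z,17Z)-icosa-11,14,17-trienenitrile F5 by alkylation with the bromide. Partial reduction with DIBAL-H in toluene at −78 °C and hydrolysis with aqueous tartaric acid should return the route to 6.

Further compounds
F1 | step 5 | (11Z,14Z,17Z)-icosa-11,14,17-trien-1-yne | CC/C=C\C/C=C\C/C=C\CCCCCCCCC#C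
F2 | step 5 | (15Z,18Z,21Z)-1,1-diethoxytetracosa-15,18,21-trien-5-yn-2-one | CC/C=C\C/C=C\C/C=C\CCCCCCCCC#CCCC(=O)C(OCC)OCC
F3 | step 4 | 1,1-diethoxypropan-2-one | CCOC(OCC)C(C)=O
F4 | step 4 | 4-(dimethylamino)-1,1-diethoxybutan-2-one | CCOC(OCC)C(=O)CCN(C)C
F5 | step 2 | (11Z,14Z,17Z)-icosa-11,14,17-trienenitrile | CC/C=C\C/C=C\C/C=C\CCCCCCCCCC#N
A1 | direct plan | linolenylmagnesium bromide, [(9Z,12Z,15Z)-octadeca-9,12,15-trien-1-yl]magnesium bromide | CC/C=C\C/C=C\C/C=C\CCCCCCCC[Mg]Br
A2 | direct plan | 1H-pyrrole-2-carbaldehyde | O=Cc1ccc[nH]1
A3 | direct plan | (10Z,13Z,16Z)-1-(1H-pyrrol-2-yl)nonadeca-10,13,16-trien-1-ol (racemic) | CC/C=C\C/C=C\C/C=C\CCCCCCCCC(O)c1ccc[nH]1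
A4 | direct plan | 2-[(10Z,13Z,16Z)-nonadeca-10,13,16-trien-1-yl]-1H-pyrrole | CC/C=C\C/C=C\C/C=C\CCCCCCCCCc1ccc[nH]1
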